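**Retrosynthetic overview**
1. The last bond made is the allylic C4″–O bond of the (E)-hydroxyprenyl arm: ene/[2,3] C–H hydroxylation of the prenyl group of an otherwise complete enone acid, using a new water-free silyl selenite reagent.
2. The enone comes from its allylic alcohol (MnO2); the aryl–C1′ bond comes from a B-alkyl Suzuki coupling of an ortho-iodophenol acid with a C10 diene-diol.
3. The diene-diol comes from Brown (E)-crotylation of (2E)-4-hydroxy-4-methylpent-2-enal, which sets the methyl-bearing stereocenter; the enal comes from cross-metathesis of crotonaldehyde with 2-methylbut-3-en-2-ol.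
4. The iodophenol acid comes from ortho C-prenylation of methyl 4-hydroxy-3-iodobenzoate, saponified in the same pot.
5. No ring is formed: the benzene ring is bought and both arms stay open-chain.

Assumption: the target is the (3′S) enantiomer encoded by the given SMILES; C1′–C8′ denote the oxo-octenyl arm and C1″–C4″ the butenyl arm.

**Step 1**
Reactants: 1 methyl 4-hydroxy-3-iodobenzoate; 2 1-bromo-3-methylbut-2-ene (prenyl bromide)
Product: 4 4-hydroxy-3-iodo-5-(3-methylbut-2-en-1-yl)benzoic acid, via methyl ester 3 (not isolated)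
Conditions: NaH, toluene, 0 °C → rt; then aq NaOH, MeOH, 60 °C; HCl to pH 3
Reagents that add atoms: sodium hydroxide, [Na+].[OH-] (its oxygen becomes the acid OH)
Why: In non-polar toluene the tight sodium phenoxide ion pair of 1 is alkylated at its only free ortho carbon (phenoxide ortho C-alkylation), and the ester is then saponified in the same pot; no stereocenter is formed.

**Step 2**
Reactants: 5 (2E)-but-2-enal (crotonaldehyde); 6 2-methylbut-3-en-2-ol
Product: 7 (2E)-4-hydroxy-4-methylpent-2-enal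
Conditions: second-generation Hoveyda–Grubbs catalyst RuCl2(SIMes)(=CH-C6H4-2-OiPr) (2 mol%), CH2Cl2, 40 °C
Reagents that add atoms: none
Why: Olefin cross-metathesis between an electron-poor enal and a hindered tertiary allylic alcohol favours the hetero-coupled product as the E isomer, with propene lost; no stereocenter is formed.

**Step 3**
Reactants: 7 (2E)-4-hydroxy-4-methylpent-2-enal; 8 (2E)-but-2-ene
Product: 11 (3E,5R,6S)-2,6-dimethylocta-3,7-diene-2,5-diol, via crotylborane 9 (not isolated), via borinate 10 (not isolated)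
Conditions: 8, KOtBu, n-BuLi, THF, −78 → −45 °C; (−)-Ipc2BOMe, −78 °C; BF3·OEt2; 7 (1.5 equiv of borane per aldehyde), −78 °C; then NaOH, H2O2
Reagents that add atoms: none
Why: Brown crotylation through a closed chair (Zimmerman–Traxler) transition state: the E-crotyl geometry gives the anti adduct and the (−)-Ipc2B group directs attack to the Si face of the aldehyde, which sets C6 (the future C3′) as S and C5 as R, the free tertiary OH being tolerated at −78 °C with excess reagent.

**Step 4**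
Reactants: 11 (3E,5R,6S)-2,6-dimethylocta-3,7-diene-2,5-diol; 4 4-hydroxy-3-iodo-5-(3-methylbut-2-en-1-yl)benzoic acid
Product: 13 4-hydroxy-3-[(3S,4S,5E)-4,7-dihydroxy-3,7-dimethyloct-5-en-1-yl]-5-(3-methylbut-2-en-1-yl)benzoic acid, via alkylborane 12 (not isolated)
Conditions: 9-BBN (3.3 equiv), THF, 0 °C → rt; then 4, Pd(dppf)Cl2 (5 mol%), aq K3PO4, THF–DMF, 60 °C; 1 M HCl to pH 4, 0 °C
Reagents that add atoms: none
Why: 9-BBN adds anti-Markovnikov only to the monosubstituted terminal alkene (two more equivalents are taken up by the OH groups as borinates), and the primary B-alkyl group is transferred to the aryl iodide by B-alkyl Suzuki–Miyaura coupling on zerovalent palladium; the stereocenters are untouched (C4′ changes from R to S in name only).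

**Step 5**
Reactants: 13 4-hydroxy-3-[(3S,4S,5E)-4,7-dihydroxy-3,7-dimethyloct-5-en-1-yl]-5-(3-methylbut-2-en-1-yl)benzoic acid
Product: 14 4-hydroxy-3-[(3S,5E)-7-hydroxy-3,7-dimethyl-4-oxooct-5-en-1-yl]-5-(3-methylbut-2-en-1-yl)benzoic acid
Conditions: MnO2 (15 equiv), EtOAc, rt
Reagents that add atoms: none
Why: Allylic alcohol oxidation with MnO2 touches only the secondary allylic alcohol (the tertiary alcohol, the phenol and the isolated prenyl alkene are inert) under neutral conditions that do not epimerise the α′-stereocenter C3′.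

**Step 6**
Reactants: 14 4-hydroxy-3-[(3S,5E)-7-hydroxy-3,7-dimethyl-4-oxooct-5-en-1-yl]-5-(3-methylbut-2-en-1-yl)benzoic acid
Product: 17 4-hydroxy-3-[(2E)-4-hydroxy-3-methylbut-2-en-1-yl]-5-[(3S,5E)-7-hydroxy-3,7-dimethyl-4-oxooct-5-en-1-yl]benzoic acid, via tris(trimethylsilyl) derivative 15 (not isolated), via divalent selenium ester 16 (not isolated)
Conditions: BSA (N,O-bis(trimethylsilyl)acetamide, 3.3 equiv), ClCH2CH2Cl, rt; then (Me3SiO)2SeO (1.1 equiv, made from H2SeO3 and BSA), 40 °C; aq citric acid, MeOH, rt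
Reagents that add atoms: bis(trimethylsilyl) selenite, C[Si](C)(C)O[Se](=O)O[Si](C)(C)C (gives the new oxygen; made in the flask from selenous acid, O[Se](=O)O)
Why: Proposed new method: a Riley-type allylic hydroxylation run water-free with stoichiometric bis(trimethylsilyl) selenite on the transiently persilylated substrate — the tetravalent Se=O adds to the only electron-rich alkene in an ene reaction (Se to C2″, H from the E-methyl), the allylseleninic silyl ester undergoes a [2,3]-sigmatropic shift that puts oxygen on the terminal carbon and restores the trisubstituted alkene as the E isomer, and the product stays parked as a divalent selenium ester (no water and no excess oxidant, so no enal) until the citric acid work-up, while silylation keeps the ortho-phenol and the acid from forming aryl selenites or cyclising onto the activated prenyl unit; the closest known reaction type is the SeO2 (Riley) and SeO2/tBuOOH allylic hydroxylation, and no stereocenter is formed or touched.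

**Compound list**
1 | methyl 4-hydroxy-3-iodobenzoate | COC(=O)c1ccc(O)c(I)c1 | starting material
2 | 1-bromo-3-methylbut-2-ene (prenyl bromide) | CC(C)=CCBr | starting material
3 | methyl 4-hydroxy-3-iodo-5-(3-methylbut-2-en-1-yl)benzoate | COC(=O)c1cc(I)c(O)c(CC=C(C)C)c1 | intermediate (not isolated)
4 | 4-hydroxy-3-iodo-5-(3-methylbut-2-en-1-yl)benzoic acid | OC(=O)c1cc(I)c(O)c(CC=C(C)C)c1 | intermediate
5 | (2E)-but-2-enal (crotonaldehyde) | C/C=C/C=O | starting material
6 | 2-methylbut-3-en-2-ol | CC(C)(O)C=C | starting material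
7 | (2E)-4-hydroxy-4-methylpent-2-enal | CC(C)(O)/C=C/C=O | intermediate
8 | (2E)-but-2-ene | C/C=C/C | starting material
9 | (2E)-but-2-en-1-yl-diisopinocampheylborane, the antipode made from (−)-Ipc2BOMe ((+)-α-pinene series) | C/C=C/CB([C@@H]1C[C@@H]2C[C@H]([C@H]1C)C2(C)C)[C@@H]1C[C@@H]2C[C@H]([C@H]1C)C2(C)C | intermediate (not isolated)
10 | (3E,5R,6S)-2-hydroxy-2,6-dimethylocta-3,7-dien-5-yl diisopinocampheylborinate (same Ipc series) | C=C[C@H](C)[C@H](OB([C@@H]1C[C@@H]2C[C@H]([C@H]1C)C2(C)C)[C@@H]1C[C@@H]2C[C@H]([C@H]1C)C2(C)C)/C=C/C(C)(C)O | intermediate (not isolated)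
11 | (3E,5R,6S)-2,6-dimethylocta-3,7-diene-2,5-diol | C=C[C@H](C)[C@H](O)/C=C/C(C)(C)O | intermediate
12 | 9-[(3S,4S,5E)-4,7-bis(9-borabicyclo[3.3.1]nonan-9-yloxy)-3,7-dimethyloct-5-en-1-yl]-9-borabicyclo[3.3.1]nonane | B1(CC[C@H](C)[C@H](OB2C3CCCC2CCC3)/C=C/C(C)(C)OB2C3CCCC2CCC3)C2CCCC1CCC2 | intermediate (not isolated)
13 | 4-hydroxy-3-[(3S,4S,5E)-4,7-dihydroxy-3,7-dimethyloct-5-en-1-yl]-5-(3-methylbut-2-en-1-yl)benzoic acid | OC(=O)c1cc(CC=C(C)C)c(O)c(CC[C@H](C)[C@H](O)/C=C/C(C)(C)O)c1 | intermediate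
14 | 4-hydroxy-3-[(3S,5E)-7-hydroxy-3,7-dimethyl-4-oxooct-5-en-1-yl]-5-(3-methylbut-2-en-1-yl)benzoic acid | OC(=O)c1cc(CC=C(C)C)c(O)c(CC[C@H](C)C(=O)/C=C/C(C)(C)O)c1 | intermediate
15 | trimethylsilyl 3-[(3S,5E)-3,7-dimethyl-4-oxo-7-(trimethylsilyloxy)oct-5-en-1-yl]-5-(3-methylbut-2-en-1-yl)-4-(trimethylsilyloxy)benzoate | C[Si](C)(C)OC(=O)c1cc(CC=C(C)C)c(O[Si](C)(C)C)c(CC[C@H](C)C(=O)/C=C/C(C)(C)O[Si](C)(C)C)c1 | intermediate (not isolated)
16 | trimethylsilyl 3-[(3S,5E)-3,7-dimethyl-4-oxo-7-(trimethylsilyloxy)oct-5-en-1-yl]-5-[(2E)-3-methyl-4-{[(trimethylsilyloxy)selanyl]oxy}but-2-en-1-yl]-4-(trimethylsilyloxy)benzoate | C[Si](C)(C)OC(=O)c1cc(C/C=C(\C)CO[Se]O[Si](C)(C)C)c(O[Si](C)(C)C)c(CC[C@H](C)C(=O)/C=C/C(C)(C)O[Si](C)(C)C)c1 | intermediate (not isolated)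
17 | 4-hydroxy-3-[(2E)-4-hydroxy-3-methylbut-2-en-1-yl]-5-[(3S,5E)-7-hydroxy-3,7-dimethyl-4-oxooct-5-en-1-yl]benzoic acid | C/C(=C\Cc1cc(C(=O)O)cc(CC[C@H](C)C(=O)/C=C/C(C)(C)O)c1O)CO | target

**Step count and risks**
Total steps: 6. Longest linear sequence: 5 (steps 2, 3, 4, 5, 6).

The three steps most likely to fail:

Step 1 (C- versus O-alkylation of the phenoxide, moderate yield expected). Fallback, setting out from 1 and coming back at 3: 1 is O-alkylated with 2 (K2CO3, acetone) to methyl 3-iodo-4-[(3-methylbut-2-en-1-yl)oxy]benzoate F1. Its prenyl group is then moved from oxygen to the free ortho carbon by a [1,3] shift on magnesium silicate MgSiO3 (Florisil) in CH2Cl2 at rt to give 3, which is saponified as in step 1 to 4.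

Step 4 (two free OH groups consume 9-BBN, and the coupling partner is an unprotected iodophenol acid). Fallback, setting out from 11 and coming back at 13, with the diol masked before the boron chemistry: 11 is silylated with BSA to (3E,5R,6S)-2,6-dimethyl-2,5-bis(trimethylsilyloxy)octa-3,7-diene F2. Hydroboration with 1.1 equiv of 9-BBN gives 9-[(3S,4S,5E)-3,7-dimethyl-4,7-bis(trimethylsilyloxy)oct-5-en-1-yl]-9-borabicyclo[3.3.1]nonane F3. Coupling with 4 under the step 4 conditions gives 3-[(3S,4S,5E)-3,7-dimethyl-4,7-bis(trimethylsilyloxy)oct-5-en-1-yl]-4-hydroxy-5-(3-methylbut-2-en-1-yl)benzoic acid F4, which loses both silyl groups in the acidic work-up to give 13.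

Step 6 (the new step; risks are a sluggish ene reaction of the silyl selenite, oxidation next to the ketone, or loss of the silyl masks). Fallback with known chemistry, setting out from 4 and coming back at 17, in which the allylic C–O bond is made first on a simple substrate and carried through protected:
- 4 is acetylated (Ac2O, pyridine) to 4-acetoxy-3-iodo-5-(3-methylbut-2-en-1-yl)benzoic acid F5.
- Classical Riley hydroxylation (SeO2 cat., tBuOOH, CH2Cl2, then NaBH4 to return any enal) gives 4-acetoxy-3-[(2E)-4-hydroxy-3-methylbut-2-en-1-yl]-5-iodobenzoic acid F6.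
- TBSCl and imidazole (the silyl ester is hydrolysed on work-up) give 4-acetoxy-3-[(2E)-4-{[tert-butyl(dimethyl)silyl]oxy}-3-methylbut-2-en-1-yl]-5-iodobenzoic acid F7.
- Suzuki coupling of F7 with alkylborane 12 under the step 4 conditions, whose aqueous base also removes the acetate, gives 3-[(2E)-4-{[tert-butyl(dimethyl)silyl]oxy}-3-methylbut-2-en-1-yl]-5-[(3S,4S,5E)-4,7-dihydroxy-3,7-dimethyloct-5-en-1-yl]-4-hydroxybenzoic acid F8.
- MnO2 then oxidises only the secondary allylic alcohol, the primary one being silylated, to 3-[(2E)-4-{[tert-butyl(dimethyl)silyl]oxy}-3-methylbut-2-en-1-yl]-4-hydroxy-5-[(3S,5E)-7-hydroxy-3,7-dimethyl-4-oxooct-5-en-1-yl]benzoic acid F9.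
- HF·pyridine in THF gives 17.

**Further compounds**
F1 | step 1 | methyl 3-iodo-4-[(3-methylbut-2-en-1-yl)oxy]benzoate | COC(=O)c1ccc(OCC=C(C)C)c(I)c1
F2 | step 4 | (3E,5R,6S)-2,6-dimethyl-2,5-bis(trimethylsilyloxy)octa-3,7-diene | C=C[C@H](C)[C@H](O[Si](C)(C)C)/C=C/C(C)(C)O[Si](C)(C)C
F3 | step 4 | 9-[(3S,4S,5E)-3,7-dimethyl-4,7-bis(trimethylsilyloxy)oct-5-en-1-yl]-9-borabicyclo[3.3.1]nonane | B1(CC[C@H](C)[C@H](O[Si](C)(C)C)/C=C/C(C)(C)O[Si](C)(C)C)C2CCCC1CCC2
F4 | step 4 | 3-[(3S,4S,5E)-3,7-dimethyl-4,7-bis(trimethylsilyloxy)oct-5-en-1-yl]-4-hydroxy-5-(3-methylbut-2-en-1-yl)benzoic acid | OC(=O)c1cc(CC=C(C)C)c(O)c(CC[C@H](C)[C@H](O[Si](C)(C)C)/C=C/C(C)(C)O[Si](C)(C)C)c1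
F5 | step 6 | 4-acetoxy-3-iodo-5-(3-methylbut-2-en-1-yl)benzoic acid | CC(=O)Oc1c(I)cc(C(=O)O)cc1CC=C(C)C
F6 | step 6 | 4-acetoxy-3-[(2E)-4-hydroxy-3-methylbut-2-en-1-yl]-5-iodobenzoic acid | CC(=O)Oc1c(I)cc(C(=O)O)cc1C/C=C(\C)CO
F7 | step 6 | 4-acetoxy-3-[(2E)-4-{[tert-butyl(dimethyl)silyl]oxy}-3-methylbut-2-en-1-yl]-5-iodobenzoic acid | CC(=O)Oc1c(I)cc(C(=O)O)cc1C/C=C(\C)CO[Si](C)(C)C(C)(C)C
F8 | step 6 | 3-[(2E)-4-{[tert-butyl(dimethyl)silyl]oxy}-3-methylbut-2-en-1-yl]-5-[(3S,4S,5E)-4,7-dihydroxy-3,7-dimethyloct-5-en-1-yl]-4-hydroxybenzoic acid | OC(=O)c1cc(C/C=C(\C)CO[Si](C)(C)C(C)(C)C)c(O)c(CC[C@H](C)[C@H](O)/C=C/C(C)(C)O)c1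
F9 | step 6 | 3-[(2E)-4-{[tert-butyl(dimethyl)silyl]oxy}-3-methylbut-2-en-1-yl]-4-hydroxy-5-[(3S,5E)-7-hydroxy-3,7-dimethyl-4-oxooct-5-en-1-yl]benzoic acid | OC(=O)c1cc(C/C=C(\C)CO[Si](C)(C)C(C)(C)C)c(O)c(CC[C@H](C)C(=O)/C=C/C(C)(C)O)c1
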